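**Retrosynthetic overview**
- The target is (3R)-2,3-dihydroirigenin. The three benzyl ethers come off last by neutral hydrogenolysis, and C3 is set just before by enantioselective reduction of the tri-O-benzyl isoflavone (the isoflavone reductase step).
- The isoflavone comes from the flavanone by an oxidative 2,3-aryl shift with trivalent iodine (the isoflavone synthase step). The flavanone comes from the 2'-hydroxychalcone by oxa-Michael closure (the chalcone isomerase step). Both run in one flask.
- The chalcone comes from a Claisen–Schmidt condensation of a ring A acetophenone with a ring B aldehyde.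
- The ring A ketone comes from phloroacetophenone (dibenzylation, Elbs para-hydroxylation, O-methylation). The ring B aldehyde comes from 3-hydroxy-4,5-dimethoxybenzaldehyde.
- Rings A and B are bought; ring C is the only ring formed, in step 6.

Assumption: the presumed biosynthesis is the general isoflavonoid pathway (chalcone, flavanone, 2,3-aryl shift to the isoflavone, reduction to the isoflavanone); the stereodescriptor in the SMILES corresponds to (3R).

**Route**

Step 1
Reactants: 1 1-(2,4,6-trihydroxyphenyl)ethanone (phloroacetophenone)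
Product: 2 1-[2,4-bis(benzyloxy)-6-hydroxyphenyl]ethanone
Conditions: BnBr (2.05 equiv), K2CO3 (2.2 equiv), DMF, 20 to 60 °C
Reagents that add atoms: benzyl bromide, BrCc1ccccc1
Why: Williamson etherification in which the 4-OH and one ortho OH are alkylated while the last ortho OH stays free because it is hydrogen-bonded to the acetyl carbonyl.

Step 2
Reactants: 2 1-[2,4-bis(benzyloxy)-6-hydroxyphenyl]ethanone
Product: 4 1-[2,4-bis(benzyloxy)-3,6-dihydroxyphenyl]ethanone, via aryl potassium sulfate 3 (not isolated)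
Conditions: K2S2O8 (1.2 equiv), aq. NaOH, pyridine, 10–20 °C; then 2 M HCl, 80 °C
Reagents that add atoms: potassium peroxodisulfate, [K+].[K+].[O-]S(=O)(=O)OOS(=O)(=O)[O-]
Why: Elbs persulfate oxidation, in which the phenoxide attacks the peroxide through the only carbon para to the free OH and acid hydrolysis of the aryl sulfate unmasks the oxygen that becomes O-6 of the chromanone.

Step 3
Reactants: 4 1-[2,4-bis(benzyloxy)-3,6-dihydroxyphenyl]ethanone
Product: 5 1-[2,4-bis(benzyloxy)-6-hydroxy-3-methoxyphenyl]ethanone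
Conditions: MeI (1.05 equiv), K2CO3 (1.1 equiv), acetone, 20–40 °C
Reagents that add atoms: iodomethane, CI
Why: Selective Williamson O-methylation of the non-chelated phenol, the chelated ortho-hydroxy ketone OH being far less nucleophilic (classical for 2,5-dihydroxy-4,6-dialkoxyacetophenones).

Step 4
Reactants: 6 3-hydroxy-4,5-dimethoxybenzaldehyde
Product: 7 3-(benzyloxy)-4,5-dimethoxybenzaldehyde
Conditions: BnBr (1.1 equiv), K2CO3, DMF, 20 °C
Reagents that add atoms: benzyl bromide, BrCc1ccccc1
Why: Williamson etherification of the only phenol, needed because a free guaiacol-type phenol would not survive the trivalent iodine oxidant of step 6.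

Step 5
Reactants: 5 1-[2,4-bis(benzyloxy)-6-hydroxy-3-methoxyphenyl]ethanone; 7 3-(benzyloxy)-4,5-dimethoxybenzaldehyde
Product: 8 (E)-1-[2,4-bis(benzyloxy)-6-hydroxy-3-methoxyphenyl]-3-[3-(benzyloxy)-4,5-dimethoxyphenyl]prop-2-en-1-one
Conditions: KOH (50% aq.), EtOH, 20 °C, 24–48 h; then cold dilute HCl to pH 5
Reagents that add atoms: none
Why: Claisen–Schmidt aldol condensation of the methyl ketone enolate with the non-enolisable aldehyde, E1cB dehydration giving the E-chalcone.

Step 6
Reactants: 8 (E)-1-[2,4-bis(benzyloxy)-6-hydroxy-3-methoxyphenyl]-3-[3-(benzyloxy)-4,5-dimethoxyphenyl]prop-2-en-1-one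
Product: 11 5,7-bis(benzyloxy)-3-[3-(benzyloxy)-4,5-dimethoxyphenyl]-6-methoxy-4H-chromen-4-one, via racemic flavanone 9 (not isolated), via 3-iodanyl flavanone 10 (not isolated)
Conditions: TsOH·H2O (0.2 equiv), MeCN, 80 °C until 8 is consumed; then PhI(OH)OTs (Koser's reagent, 1.2 equiv), 60–80 °C
Reagents that add atoms: none
Why: Acid-catalysed 6-endo oxa-Michael closure (chalcone–flavanone isomerisation, favoured by the 6'-benzyloxy group) forms ring C and masks the oxidation-prone para-methoxyphenol, after which Koser's reagent attacks the flavanone enol at C3 trans to the 2-aryl group and the electron-rich aryl migrates from C2 to C3 with loss of PhI (hypervalent-iodine oxidative 2,3-aryl shift, known for flavanones in MeCN), the C2 oxocarbenium ion then losing H-3 to give the achiral isoflavone.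

Step 7
Reactants: 11 5,7-bis(benzyloxy)-3-[3-(benzyloxy)-4,5-dimethoxyphenyl]-6-methoxy-4H-chromen-4-one
Product: 13 (3R,4R)-5,7-bis(benzyloxy)-3-[3-(benzyloxy)-4,5-dimethoxyphenyl]-6-methoxychroman-4-ol, via racemic isoflavanone 12 (not isolated)
Conditions: RuCl(p-cymene)[(R,R)-TsDPEN] (5 mol %), HCO2H/Et3N (5:2), EtOAc, 40 °C
Reagents that add atoms: none
Why: Noyori–Ikariya asymmetric transfer hydrogenation, in which conjugate reduction gives the isoflavanone that racemises quickly under Et3N and the (R,R) catalyst then reduces the (3R) enantiomer faster (dynamic kinetic resolution), setting C4 as R by the usual aryl ketone model and C3 as R through the cis preference.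

Step 8
Reactants: 13 (3R,4R)-5,7-bis(benzyloxy)-3-[3-(benzyloxy)-4,5-dimethoxyphenyl]-6-methoxychroman-4-ol
Product: 14 (3R)-5,7-bis(benzyloxy)-3-[3-(benzyloxy)-4,5-dimethoxyphenyl]-6-methoxychroman-4-one
Conditions: Dess–Martin periodinane (1.3 equiv), CH2Cl2, 0 to 20 °C; filtration through silica, no basic wash
Reagents that add atoms: none
Why: Dess–Martin oxidation of the benzylic alcohol under non-basic conditions restores the C4 ketone without enolising C3, so the (3R) centre from step 7 is kept and only the C4 centre is removed.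

Step 9
Reactants: 14 (3R)-5,7-bis(benzyloxy)-3-[3-(benzyloxy)-4,5-dimethoxyphenyl]-6-methoxychroman-4-one
Product: 15 (3R)-5,7-dihydroxy-3-(3-hydroxy-4,5-dimethoxyphenyl)-6-methoxychroman-4-one
Conditions: H2 (1 atm), Pd/C (10 wt %), EtOAc, 20 °C
Reagents that add atoms: none
Why: Neutral hydrogenolysis of the three benzyl ethers over palladium on carbon, with no acid or base present to epimerise the α-aryl ketone centre and with the ketone deactivated by its chelated 5-OH once that is unmasked.

**Compound list**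

1 | 1-(2,4,6-trihydroxyphenyl)ethanone | CC(=O)c1c(O)cc(O)cc1O | starting material
2 | 1-[2,4-bis(benzyloxy)-6-hydroxyphenyl]ethanone | CC(=O)c1c(O)cc(OCc2ccccc2)cc1OCc3ccccc3 | intermediate
3 | potassium 3-acetyl-2,6-bis(benzyloxy)-4-hydroxyphenyl sulfate | CC(=O)c1c(O)cc(OCc2ccccc2)c(OS(=O)(=O)[O-])c1OCc3ccccc3.[K+] | intermediate
4 | 1-[2,4-bis(benzyloxy)-3,6-dihydroxyphenyl]ethanone | CC(=O)c1c(O)cc(OCc2ccccc2)c(O)c1OCc3ccccc3 | intermediate
5 | 1-[2,4-bis(benzyloxy)-6-hydroxy-3-methoxyphenyl]ethanone | CC(=O)c1c(O)cc(OCc2ccccc2)c(OC)c1OCc3ccccc3 | intermediate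
6 | 3-hydroxy-4,5-dimethoxybenzaldehyde | COc1cc(C=O)cc(O)c1OC | starting material
7 | 3-(benzyloxy)-4,5-dimethoxybenzaldehyde | COc1cc(C=O)cc(OCc2ccccc2)c1OC | intermediate
8 | (E)-1-[2,4-bis(benzyloxy)-6-hydroxy-3-methoxyphenyl]-3-[3-(benzyloxy)-4,5-dimethoxyphenyl]prop-2-en-1-one | COc1cc(/C=C/C(=O)c2c(O)cc(OCc3ccccc3)c(OC)c2OCc4ccccc4)cc(OCc5ccccc5)c1OC | intermediate
9 | racemic 5,7-bis(benzyloxy)-2-[3-(benzyloxy)-4,5-dimethoxyphenyl]-6-methoxychroman-4-one | COc1cc(C2CC(=O)c3c(OCc4ccccc4)c(OC)c(OCc5ccccc5)cc3O2)cc(OCc6ccccc6)c1OC | intermediate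
10 | racemic trans-5,7-bis(benzyloxy)-2-[3-(benzyloxy)-4,5-dimethoxyphenyl]-6-methoxy-3-[phenyl(tosyloxy)-λ3-iodanyl]chroman-4-one (one enantiomer drawn) | COc1cc([C@H]2Oc3cc(OCc4ccccc4)c(OC)c(OCc5ccccc5)c3C(=O)[C@@H]2[I](c7ccccc7)OS(=O)(=O)c8ccc(C)cc8)cc(OCc6ccccc6)c1OC | intermediate
11 | 5,7-bis(benzyloxy)-3-[3-(benzyloxy)-4,5-dimethoxyphenyl]-6-methoxy-4H-chromen-4-one (tri-O-benzylirigenin) | COc1cc(-c2coc3cc(OCc4ccccc4)c(OC)c(OCc5ccccc5)c3c2=O)cc(OCc6ccccc6)c1OC | intermediate
12 | racemic 5,7-bis(benzyloxy)-3-[3-(benzyloxy)-4,5-dimethoxyphenyl]-6-methoxychroman-4-one | COc1cc(C2COc3cc(OCc4ccccc4)c(OC)c(OCc5ccccc5)c3C2=O)cc(OCc6ccccc6)c1OC | intermediate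
13 | (3R,4R)-5,7-bis(benzyloxy)-3-[3-(benzyloxy)-4,5-dimethoxyphenyl]-6-methoxychroman-4-ol (3,4-cis) | COc1cc([C@@H]2COc3cc(OCc4ccccc4)c(OC)c(OCc5ccccc5)c3[C@@H]2O)cc(OCc6ccccc6)c1OC | intermediate
14 | (3R)-5,7-bis(benzyloxy)-3-[3-(benzyloxy)-4,5-dimethoxyphenyl]-6-methoxychroman-4-one | COc1cc([C@@H]2COc3cc(OCc4ccccc4)c(OC)c(OCc5ccccc5)c3C2=O)cc(OCc6ccccc6)c1OC | intermediate
15 | (3R)-5,7-dihydroxy-3-(3-hydroxy-4,5-dimethoxyphenyl)-6-methoxychroman-4-one | COc1cc([C@@H]2COc3cc(O)c(OC)c(O)c3C2=O)cc(O)c1OC | target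

**Step count**
- Total: 9 steps.
- Longest linear sequence: 8 steps (steps 1, 2, 3, 5, 6, 7, 8, 9, from 1 to 15).

**Steps most likely to fail, with fallbacks**

1. Step 6 (one-flask ring closure and 2,3-aryl shift). Possible failures are dehydrogenation to the flavone, attack of the iodane on C8 of ring A, and oxidation of any uncyclised chalcone at its para-methoxyphenol. The fallback moves the aryl shift to the open chain. It sets out from 8, which is acetylated (Ac2O, pyridine) to 3,5-bis(benzyloxy)-2-{(E)-3-[3-(benzyloxy)-4,5-dimethoxyphenyl]prop-2-enoyl}-4-methoxyphenyl acetate F1. Oxidative rearrangement with Tl(NO3)3·3H2O in MeOH/HC(OMe)3 gives 3,5-bis(benzyloxy)-2-{2-[3-(benzyloxy)-4,5-dimethoxyphenyl]-3,3-dimethoxypropanoyl}-4-methoxyphenyl acetate F2. HCl in MeOH at 50 °C removes the acetate and closes ring C, and the route is rejoined at 11.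

2. Step 2 (Elbs oxidation). The dibenzyl ether is poorly soluble in aqueous alkali and Elbs yields are typically modest. The fallback replaces steps 2 and 3 by oxidative dearomatisation and reductive rearomatisation. It sets out from 2, which is oxidised with PhI(OAc)2 (2.2 equiv) in MeOH to 2-acetyl-3,5-bis(benzyloxy)-4,4-dimethoxycyclohexa-2,5-dien-1-one F3. Reduction with Zn dust in AcOH rearomatises it with loss of one methoxy group, and the route is rejoined at 5.

3. Step 7 (transfer hydrogenation with dynamic kinetic resolution). The C4 carbonyl is flanked by the 5-benzyloxy group and may be reduced slowly or with low selectivity; the sense of induction should be confirmed on the first batch. The fallback sets C3 by enantioselective protonation and replaces steps 7 and 8. It sets out from 11, which undergoes 1,4-reduction with LiBH(s-Bu)3 in THF at −78 °C and trapping with Me3SiCl to give {5,7-bis(benzyloxy)-3-[3-(benzyloxy)-4,5-dimethoxyphenyl]-6-methoxy-2H-chromen-4-yl}oxy(trimethyl)silane F4. Catalytic enantioselective protonation with BINAP(AuCl)2/AgBF4 in EtOH–CH2Cl2 (ligand enantiomer giving the 3R ketone, chosen by test) then rejoins the route at 14.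

Further compounds
F1 | step 6 | 3,5-bis(benzyloxy)-2-{(E)-3-[3-(benzyloxy)-4,5-dimethoxyphenyl]prop-2-enoyl}-4-methoxyphenyl acetate | COc1cc(/C=C/C(=O)c2c(OC(C)=O)cc(OCc3ccccc3)c(OC)c2OCc4ccccc4)cc(OCc5ccccc5)c1OC
F2 | step 6 | racemic 3,5-bis(benzyloxy)-2-{2-[3-(benzyloxy)-4,5-dimethoxyphenyl]-3,3-dimethoxypropanoyl}-4-methoxyphenyl acetate | COc1cc(C(C(OC)OC)C(=O)c2c(OC(C)=O)cc(OCc3ccccc3)c(OC)c2OCc4ccccc4)cc(OCc5ccccc5)c1OC
F3 | step 2 | 2-acetyl-3,5-bis(benzyloxy)-4,4-dimethoxycyclohexa-2,5-dien-1-one | CC(=O)C1=C(OCc2ccccc2)C(OC)(OC)C(OCc3ccccc3)=CC1=O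
F4 | step 7 | {5,7-bis(benzyloxy)-3-[3-(benzyloxy)-4,5-dimethoxyphenyl]-6-methoxy-2H-chromen-4-yl}oxy(trimethyl)silane | COc1cc(C2=C(O[Si](C)(C)C)c3c(OCc4ccccc4)c(OC)c(OCc5ccccc5)cc3OC2)cc(OCc6ccccc6)c1OC
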